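**Retrosynthetic overview**
1. Endgame: the C15 acid comes from a silyl ether; the ring B enone (C5=C6–C7=O) comes from a C5 tertiary alcohol by syn-dehydration and allylic oxidation; the C4 acetoxymethyl group comes from a C4 allyl group (Wacker oxidation, then Baeyer–Villiger oxidation).
2. Key disconnection: C2–C3 and the ring-fusion bond C5–C10 are made together by a thermal oxy-Cope/Claisen/transannular carbonyl-ene cascade of the monocyclic allyl ether 16, which also creates quaternary C4.
3. Enabling feature: in ring A the string C3–C4–C5–C10–C1–C2 is a hexa-1,5-diene retron folded over the ring-fusion bond; C5 (β-carbon of the ring B enone) can be a carbinol carbon, C4 is a quaternary α-carbon, and quaternary C9 leaves C2–H as the only ene hydrogen.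
4. Ring order: ring B is made first as a cyclohexane (from 3,4-dimethylanisole); in the key step it is opened at C5–C10 to a ten-membered ring, then rings A and B are closed together by the new C5–C10 bond.
5. Cascade substrate: conjugate addition of the side-chain Grignard reagent (from methyl hydrogen (R)-3-methylglutarate) to (S)-3,4-dimethylcyclohex-2-enone, enolate vinylation at C10, isopropenyl addition at C5, O-allylation.

Key step: step 11

**Remarks on the chemistry**
- Halimane numbering of the target is used: ring A = C1–C5, C10; ring B = C5–C10; side chain C11–C15; C4 carries CH3 and CH2OAc.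
- SC = (3R)-5-[(tert-butyldimethylsilyl)oxy]-3-methylpentyl (C11–C15 with the C13 methyl).
- R/S descriptors of intermediates change with substituent priorities; no stereocenter is inverted after it is set.
- Assumption: the cinchona-derived amine catalyst of step 2 is used in the pseudoenantiomeric series that gives (S)-4.

**Route**

Step 1
Reactants: 1 3,4-dimethylanisole
Product: 3 3,4-dimethylcyclohex-3-en-1-one, via Birch diene 2 (not isolated)
Conditions: Li, NH3(l), t-BuOH, THF, −78 → −33 °C; then (CO2H)2, MeOH/H2O, rt
Reagents that add atoms: water, O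
Why: Birch reduction leaves the methoxy and both methyl groups on the two remaining double bonds, and mild oxalic acid hydrolysis of the enol ether should stop at the β,γ-unsaturated ketone (no stereocenter).

Step 2
Reactants: 3 3,4-dimethylcyclohex-3-en-1-one
Product: 4 (S)-3,4-dimethylcyclohex-2-en-1-one
Conditions: cinchona-derived chiral primary amine catalyst (9-amino-9-deoxy-epi-cinchona type, 10 mol %), carboxylic acid co-catalyst, toluene, rt
Reagents that add atoms: none
Why: Enantioselective olefin isomerization by dienamine catalysis (γ-protonation of the dienamine, then hydrolysis) should move the double bond into conjugation and set C8 (S in 4) under control of the chiral amine.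

Step 3
Reactants: 5 (R)-5-methoxy-3-methyl-5-oxopentanoic acid
Product: 6 methyl (R)-5-hydroxy-3-methylpentanoate
Conditions: BH3·SMe2, THF, 0 °C → rt
Reagents that add atoms: none
Why: Chemoselective borane reduction of a carboxylic acid beside a methyl ester; the C13 stereocenter is not touched.

Step 4
Reactants: 6 methyl (R)-5-hydroxy-3-methylpentanoate
Product: 7 methyl (S)-5-bromo-3-methylpentanoate
Conditions: CBr4, PPh3, CH2Cl2, 0 °C
Reagents that add atoms: carbon tetrabromide, BrC(Br)(Br)Br
Why: Appel bromination of the primary alcohol (substitution at a CH2, stereocenter remote).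

Step 5
Reactants: 7 methyl (S)-5-bromo-3-methylpentanoate
Product: 8 (S)-5-bromo-3-methylpentan-1-ol
Conditions: i-Bu2AlH, CH2Cl2, −78 → 0 °C
Reagents that add atoms: none
Why: Aluminium hydride reduction of the ester to the primary alcohol; the primary bromide is inert at low temperature.

Step 6
Reactants: 8 (S)-5-bromo-3-methylpentan-1-ol
Product: 9 (S)-[(5-bromo-3-methylpentyl)oxy](tert-butyl)dimethylsilane
Conditions: t-BuMe2SiCl, imidazole, DMF, rt
Reagents that add atoms: tert-butyldimethylsilyl chloride, CC(C)(C)[Si](C)(C)Cl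
Why: Imidazole-promoted silyl ether formation at a primary alcohol.

Step 7
Reactants: 9 (S)-[(5-bromo-3-methylpentyl)oxy](tert-butyl)dimethylsilane; 4 (S)-3,4-dimethylcyclohex-2-en-1-one
Product: 11 {[(3R,4S)-3-SC-3,4-dimethylcyclohex-1-en-1-yl]oxy}trimethylsilane, via Grignard reagent 10 (not isolated)
Conditions: Mg, THF, rt; then 4, CuBr·SMe2 (10 mol %), Me3SiCl, DMPU, THF, −78 °C; Et3N quench
Reagents that add atoms: chlorotrimethylsilane, C[Si](C)(C)Cl
Why: Copper-catalysed, Me3SiCl-accelerated conjugate addition of a Grignard reagent: the nucleophile should add to C9 anti to the C8 methyl of the half-chair enone, forming quaternary C9 with its methyl cis to the C8 methyl, and the enolate is trapped regiospecifically toward C10 as the silyl enol ether.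

Step 8
Reactants: 11 {[(3R,4S)-3-SC-3,4-dimethylcyclohex-1-en-1-yl]oxy}trimethylsilane
Product: 14 (2R,3R,4S)-3-SC-3,4-dimethyl-2-vinylcyclohexan-1-one, via lithium enolate 12 (not isolated), via sulfoxide adduct 13 (not isolated)
Conditions: MeLi, THF, 0 °C; CH2=CHS(O)Ph, −78 → −20 °C; aq. NH4Cl; then toluene, CaCO3, 110 °C
Reagents that add atoms: phenyl vinyl sulfoxide, C=CS(=O)c1ccccc1
Why: The regiodefined lithium enolate (Si–O cleavage by MeLi) should undergo Michael addition to phenyl vinyl sulfoxide, a vinyl cation equivalent, on the face anti to the axial C9 methyl (C10 R, vinyl cis to the C9 side chain), and thermal syn-elimination of PhSOH (sulfoxide pyrolysis) releases the vinyl group without conjugation.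

Step 9
Reactants: 14 (2R,3R,4S)-3-SC-3,4-dimethyl-2-vinylcyclohexan-1-one
Product: 15 (1S,2R,3R,4S)-3-SC-3,4-dimethyl-1-(prop-1-en-2-yl)-2-vinylcyclohexan-1-ol
Conditions: CeCl3 (anhydrous), CH2=C(CH3)MgBr, THF, −78 °C
Reagents that add atoms: isopropenylmagnesium bromide, CC(=C)[Mg]Br
Why: Organocerium 1,2-addition (non-basic, so the α-vinyl ketone is not enolised): equatorial attack anti to the C10 vinyl group, the axial path being blocked by the axial C9 substituent, should give the trans-1,2-dialkenyl carbinol (C5 S, OH cis to vinyl).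

Step 10
Reactants: 15 (1S,2R,3R,4S)-3-SC-3,4-dimethyl-1-(prop-1-en-2-yl)-2-vinylcyclohexan-1-ol
Product: 16 (1S,2R,3R,4S)-1-(allyloxy)-3-SC-3,4-dimethyl-1-(prop-1-en-2-yl)-2-vinylcyclohexane
Conditions: NaH, allyl bromide, Bu4NI (cat.), DMF, 0 °C → rt
Reagents that add atoms: allyl bromide, C=CCBr
Why: Williamson etherification of the tertiary sodium alkoxide; no stereocenter is affected.

Step 11
Reactants: 16 (1S,2R,3R,4S)-1-(allyloxy)-3-SC-3,4-dimethyl-1-(prop-1-en-2-yl)-2-vinylcyclohexane
Product: 19 (4R,5R,8S,9R,10S)-4-allyl-4,8,9-trimethyl-9-SC-Δ1-octalin-5-ol (trans-fused; 5-OH anti to 10-H), via macrocyclic allyl enol ether 17 (not isolated), via allyl cyclodecenone 18 (not isolated)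
Conditions: toluene (0.02 M), Et3N (0.2 equiv), sealed vessel (microwave), 210 °C
Reagents that add atoms: none
Why: On heating, the trans-1,2-dialkenyl ether should undergo a [3,3] oxy-Cope shift through a chair transition state (both alkenyl groups equatorial) that cleaves the old ring B bond C5–C10 and creates C2–C3, giving the ten-membered allyl enol ether 17 in which C5 and C10 are no longer bonded; a Claisen rearrangement then moves the allyl group from O to C4 (ketone 18), and a transannular carbonyl-ene reaction (C10=C1 as ene with a C2–H, C5=O as enophile) creates the ring-fusion bond C5–C10 together with the C1=C2 olefin. The closest known reaction type is the thermal tandem oxy-Cope/Claisen/ene reaction of allyl ethers of 1,2-dialkenylcyclohexanols, which gives decalinols with a quaternary carbon next to the carbinol. Ring closures: the Cope step is a four-carbon ring expansion (six- to ten-membered), and the ene step is a transannular 1,6-closure through a six-membered cyclic transition state that forms rings A and B at once as a trans-fused pair. C4 is controlled by the C5 configuration of 16: the chair Cope step fixes the enol ether geometry (O cis to C3) and the face from which C10 has departed, and the allyl group can reach C4 only from the opposite, outer face of the ten-membered ring, which places the future CH2OAc carbon cis to the C9 side chain. C10 and the transient C5 carbinol are set in the ene step, the alkene and carbonyl being free to turn through the ring (Curtin–Hammett conditions), through the trans-fused transition state that keeps C4 anti to quaternary C9 and the C8 methyl equatorial, which should give 10-H cis to the C9 side chain and anti to 5-OH. The step needs chair-over-boat selectivity in the Cope event, a Claisen step faster than any flipping of the tetrasubstituted enol ether, and a single ene regiochemistry; the diequatorial alkenyl groups of 16, the bulk of the O-allyl/methyl pair and the quaternary C9 (C2–H is the only allylic hydrogen) secure these, and Et3N suppresses ionisation of the tertiary allylic ether.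

Step 12
Reactants: 19 (4R,5R,8S,9R,10S)-4-allyl-4,8,9-trimethyl-9-SC-Δ1-octalin-5-ol
Product: 20 (4S,5R,8S,9R,10S)-4,8,9-trimethyl-4-(2-oxopropyl)-9-SC-Δ1-octalin-5-ol
Conditions: PdCl2 (10 mol %), CuCl, O2 (1 atm), DMF/H2O 7:1, rt
Reagents that add atoms: water, O
Why: Wacker–Tsuji oxidation: the monosubstituted terminal olefin should be oxidised with Markovnikov selectivity to the methyl ketone much faster than the 1,2-disubstituted ring olefin.

Step 13
Reactants: 20 (4S,5R,8S,9R,10S)-4,8,9-trimethyl-4-(2-oxopropyl)-9-SC-Δ1-octalin-5-ol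
Product: 21 (4S,5R,8S,9R,10S)-4,8,9-trimethyl-4-(2-oxopropyl)-9-SC-decalin-5-ol
Conditions: H2 (1 atm), Pd/C (10 %), EtOAc, rt
Reagents that add atoms: none
Why: Heterogeneous hydrogenation of the cis-disubstituted C1=C2 olefin; ketone, tertiary alcohol and silyl ether are inert and no stereocenter is formed.

Step 14
Reactants: 21 (4S,5R,8S,9R,10S)-4,8,9-trimethyl-4-(2-oxopropyl)-9-SC-decalin-5-ol
Product: 22 (4S,5R,8S,9R,10S)-4-(acetoxymethyl)-4,8,9-trimethyl-9-SC-decalin-5-ol
Conditions: mCPBA, NaHCO3, CH2Cl2, rt (extended time)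
Reagents that add atoms: 3-chloroperbenzoic acid, OOC(=O)c1cccc(Cl)c1
Why: Baeyer–Villiger oxidation with migration of the primary CH2 group in preference to methyl converts the acetonyl group into the acetoxymethyl group; C4 is not involved.

Step 15
Reactants: 22 (4S,5R,8S,9R,10S)-4-(acetoxymethyl)-4,8,9-trimethyl-9-SC-decalin-5-ol
Product: 23 (4R,8S,9R,10S)-4-(acetoxymethyl)-4,8,9-trimethyl-9-SC-Δ5-octalin
Conditions: Burgess reagent (methyl N-(triethylammoniosulfonyl)carbamate), benzene, 50 °C
Reagents that add atoms: none
Why: Burgess dehydration is a syn-elimination: the axial 5-OH of the trans-decalin has a cis hydrogen only at C6 (10-H is anti, C4 is quaternary), so the 5,6-olefin should result.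

Step 16
Reactants: 23 (4R,8S,9R,10S)-4-(acetoxymethyl)-4,8,9-trimethyl-9-SC-Δ5-octalin
Product: 24 (4R,8R,9S,10S)-4-(acetoxymethyl)-4,8,9-trimethyl-9-SC-Δ5-octalin-7-one
Conditions: CrO3, 3,5-dimethylpyrazole, CH2Cl2, −20 °C
Reagents that add atoms: chromium trioxide, O=[Cr](=O)=O
Why: Allylic oxidation with the CrO3–3,5-dimethylpyrazole complex at the only allylic CH2 (C7) should give the enone; the tertiary C10–H is shielded by quaternary C9, and in the enone C10 is γ-epimerisable toward the natural, all-equatorial arrangement.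

Step 17
Reactants: 24 (4R,8R,9S,10S)-4-(acetoxymethyl)-4,8,9-trimethyl-9-SC-Δ5-octalin-7-one
Product: 27 (4R,8R,9S,10S,13R)-18-acetoxy-7-oxohalim-5-en-15-oic acid (target), via primary alcohol 25 (not isolated), via aldehyde 26 (not isolated)
Conditions: CrO3, H2SO4, H2O, acetone, 0 °C → rt
Reagents that add atoms: water, O
Why: Acidic CrO3 (Jones oxidation) cleaves the primary silyl ether and oxidises the alcohol through the aldehyde hydrate to the carboxylic acid; acetate and enone are stable.

**Compound list**
1 | 3,4-dimethylanisole | COc1ccc(C)c(C)c1 | starting material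
2 | 1-methoxy-4,5-dimethylcyclohexa-1,4-diene (not isolated) | COC1=CCC(C)=C(C)C1 | intermediate
3 | 3,4-dimethylcyclohex-3-en-1-one | O=C1CCC(C)=C(C)C1 | intermediate
4 | (S)-3,4-dimethylcyclohex-2-en-1-one | O=C1C=C(C)[C@@H](C)CC1 | intermediate
5 | (R)-5-methoxy-3-methyl-5-oxopentanoic acid (methyl hydrogen (R)-3-methylglutarate) | C[C@@H](CC(=O)OC)CC(=O)O | starting material
6 | methyl (R)-5-hydroxy-3-methylpentanoate | C[C@@H](CC(=O)OC)CCO | intermediate
7 | methyl (S)-5-bromo-3-methylpentanoate | C[C@@H](CC(=O)OC)CCBr | intermediate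
8 | (S)-5-bromo-3-methylpentan-1-ol | C[C@@H](CCO)CCBr | intermediate
9 | (S)-[(5-bromo-3-methylpentyl)oxy](tert-butyl)dimethylsilane | C[C@@H](CCO[Si](C)(C)C(C)(C)C)CCBr | intermediate
10 | (S)-{5-[(tert-butyldimethylsilyl)oxy]-3-methylpentyl}magnesium bromide (not isolated) | C[C@@H](CCO[Si](C)(C)C(C)(C)C)CC[Mg]Br | intermediate
11 | {[(3R,4S)-3-SC-3,4-dimethylcyclohex-1-en-1-yl]oxy}trimethylsilane | C[Si](C)(C)OC1=C[C@](C)(CC[C@@H](C)CCO[Si](C)(C)C(C)(C)C)[C@@H](C)CC1 | intermediate
12 | lithium (3R,4S)-3-SC-3,4-dimethylcyclohex-1-en-1-olate (not isolated) | [Li]OC1=C[C@](C)(CC[C@@H](C)CCO[Si](C)(C)C(C)(C)C)[C@@H](C)CC1 | intermediate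
13 | (2R,3R,4S)-3-SC-3,4-dimethyl-2-[2-(phenylsulfinyl)ethyl]cyclohexan-1-one, both sulfur epimers (not isolated) | O=C1[C@H](CCS(=O)c2ccccc2)[C@](C)(CC[C@@H](C)CCO[Si](C)(C)C(C)(C)C)[C@@H](C)CC1 | intermediate
14 | (2R,3R,4S)-3-SC-3,4-dimethyl-2-vinylcyclohexan-1-one | O=C1[C@H](C=C)[C@](C)(CC[C@@H](C)CCO[Si](C)(C)C(C)(C)C)[C@@H](C)CC1 | intermediate
15 | (1S,2R,3R,4S)-3-SC-3,4-dimethyl-1-(prop-1-en-2-yl)-2-vinylcyclohexan-1-ol | O[C@]1(C(C)=C)[C@H](C=C)[C@](C)(CC[C@@H](C)CCO[Si](C)(C)C(C)(C)C)[C@@H](C)CC1 | intermediate
16 | (1S,2R,3R,4S)-1-(allyloxy)-3-SC-3,4-dimethyl-1-(prop-1-en-2-yl)-2-vinylcyclohexane | C=CCO[C@]1(C(C)=C)[C@H](C=C)[C@](C)(CC[C@@H](C)CCO[Si](C)(C)C(C)(C)C)[C@@H](C)CC1 | intermediate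
17 | (1Z,5E,7R,8S)-1-(allyloxy)-7-SC-2,7,8-trimethylcyclodeca-1,5-diene, ring carbons trans across both double bonds (not isolated) | C=CCO/C1=C(/C)CC/C=C/[C@](C)(CC[C@@H](C)CCO[Si](C)(C)C(C)(C)C)[C@@H](C)CC1 | intermediate
18 | (2S,5E,7R,8S)-2-allyl-7-SC-2,7,8-trimethylcyclodec-5-en-1-one (not isolated) | O=C1[C@](C)(CC=C)CC/C=C/[C@](C)(CC[C@@H](C)CCO[Si](C)(C)C(C)(C)C)[C@@H](C)CC1 | intermediate
19 | (4R,5R,8S,9R,10S)-4-allyl-4,8,9-trimethyl-9-SC-Δ1-octalin-5-ol, trans-fused | C=CC[C@]1(C)CC=C[C@@H]2[C@]1(O)CC[C@H](C)[C@@]2(C)CC[C@@H](C)CCO[Si](C)(C)C(C)(C)C | intermediate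
20 | (4S,5R,8S,9R,10S)-4,8,9-trimethyl-4-(2-oxopropyl)-9-SC-Δ1-octalin-5-ol | CC(=O)C[C@]1(C)CC=C[C@@H]2[C@]1(O)CC[C@H](C)[C@@]2(C)CC[C@@H](C)CCO[Si](C)(C)C(C)(C)C | intermediate
21 | (4S,5R,8S,9R,10S)-4,8,9-trimethyl-4-(2-oxopropyl)-9-SC-decalin-5-ol | CC(=O)C[C@]1(C)CCC[C@@H]2[C@]1(O)CC[C@H](C)[C@@]2(C)CC[C@@H](C)CCO[Si](C)(C)C(C)(C)C | intermediate
22 | (4S,5R,8S,9R,10S)-4-(acetoxymethyl)-4,8,9-trimethyl-9-SC-decalin-5-ol | CC(=O)OC[C@]1(C)CCC[C@@H]2[C@]1(O)CC[C@H](C)[C@@]2(C)CC[C@@H](C)CCO[Si](C)(C)C(C)(C)C | intermediate
23 | (4R,8S,9R,10S)-4-(acetoxymethyl)-4,8,9-trimethyl-9-SC-Δ5-octalin | CC(=O)OC[C@]1(C)CCC[C@@H]2C1=CC[C@H](C)[C@@]2(C)CC[C@@H](C)CCO[Si](C)(C)C(C)(C)C | intermediate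
24 | (4R,8R,9S,10S)-4-(acetoxymethyl)-4,8,9-trimethyl-9-SC-Δ5-octalin-7-one | CC(=O)OC[C@]1(C)CCC[C@@H]2C1=CC(=O)[C@H](C)[C@@]2(C)CC[C@@H](C)CCO[Si](C)(C)C(C)(C)C | intermediate
25 | (4R,8R,9S,10S,13R)-18-acetoxy-15-hydroxyhalim-5-en-7-one (not isolated) | CC(=O)OC[C@]1(C)CCC[C@@H]2C1=CC(=O)[C@H](C)[C@@]2(C)CC[C@@H](C)CCO | intermediate
26 | (4R,8R,9S,10S,13R)-18-acetoxy-7-oxohalim-5-en-15-al (not isolated) | CC(=O)OC[C@]1(C)CCC[C@@H]2C1=CC(=O)[C@H](C)[C@@]2(C)CC[C@@H](C)CC=O | intermediate
27 | (4R,8R,9S,10S,13R)-18-acetoxy-7-oxohalim-5-en-15-oic acid | CC(=O)OC[C@]1(C)CCC[C@@H]2C1=CC(=O)[C@H](C)[C@@]2(C)CC[C@@H](C)CC(=O)O | target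

**Step count**
Total: 17 steps. Longest linear sequence: 15 steps (steps 3–17, from 5).

**Steps most likely to fail**

Step 11 (key cascade). What may go wrong: loss of the stereochemical relay from C5 to C4 (boat-type Cope event, or flipping of the enol ether unit through the ring before the slow Claisen step), thermal ionisation of the tertiary allylic ether at 210 °C, or an ene closure too slow to compete with decomposition. Fallback: the three events are run stepwise at low temperature, setting out from alcohol 15. Treatment with KH and 18-crown-6 in THF at 0 °C should trigger the anionic oxy-Cope rearrangement, and allyl bromide added at −78 °C should C-allylate the ten-membered enolate on its outer face to give ketone 18, now isolated. Me2AlCl in CH2Cl2 at −78 °C should then promote the transannular carbonyl-ene closure, and the route is rejoined at 19. This detour makes no compound outside the list (F0).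

Step 8 (enolate vinylation). What may go wrong: slow Michael addition of the hindered enolate with competing proton transfer and polymerisation of the vinyl sulfoxide, and partial loss of the C10 configuration through enolate equilibration. Fallback: the C10–vinyl bond is made by cross-coupling instead, setting out from silyl enol ether 11. Vinyl bromide, Pd2(dba)3, P(t-Bu)3 and Bu3SnF in toluene at 80 °C (fluoride-activated palladium-catalysed α-vinylation of a silyl enol ether) should give 14 directly, where the route is rejoined. This detour makes no compound outside the list (F0).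

Step 9 (isopropenyl addition). What may go wrong: poor facial selectivity, with addition cis to the C10 vinyl group giving the C5 epimer (which would relay the opposite configuration to C4), and competing enolisation of the ketone.

**Further compounds**
F0 | step 11 | none | none
F0 | step 8 | none | none
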